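**Plan**

1. Numbering (longipinane, used for these atoms in all ring intermediates): C1 ketone, C2=C3 (methyl on C3), C4 and C11 bridgehead CH, C5 the CH that carries the gem-dimethyl carbon C6, C7 (angelate), C8 (isobutyrate), C9 (CH2), C10 (quaternary, methyl).
2. Retrosynthesis: the esters come off; then C6–C7 and C8–C9 are cut together, which excises C7–C8 as an oxalyl unit and leaves a bicyclo[3.1.1]heptane with a CH2 arm on C10 and a CMe2 arm on C5. The cyclobutane C4–C5–C11–C10 is then cut at C4–C10 and C5–C11 to an acyclic vinylketene–alkene.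
3. Enabling feature: C9 and C6 are the cis-1,3 substituents that point toward each other across the cyclobutane C4–C5–C11–C10, held about 3 Å apart by the rigid bicyclo[3.1.1]heptane. A two-carbon bis-electrophile can therefore bridge them into the seven-membered ring C5–C6–C7–C8–C9–C10–C11.
4. Forward: acyclic silyl ether → intramolecular vinylketene–alkene [2+2] (cyclobutane and six-membered ring C1–C2–C3–C4–C5–C11 together) → CH2Cl arm on C10 and CMe2SO2Ph arm on C5 → dilithium/oxamide annulation (seven-membered ring) → enone, trans-diol, two esters.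
5. Stereochemistry: one carbinol (the future C1 ketone) is set by a chiral boron Lewis acid and relays C4, C10 and C11 in the [2+2]. C5 follows from hydroxyl-directed hydrogenation, C8 from catalyst-controlled transfer hydrogenation, C7 from hydroxyl-directed hydride delivery.

Key step: step 14

Assumption: in step 7 the alkene face is selected with the allylic silyloxy group on the outside, away from the ketene tether (allylic-strain model); on this basis the (5S)-carbinol of step 2 leads to the required configuration at C4, C10 and C11.

**Route**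

Step 1
Reactants: 1 ethyl 3-methylbut-2-enoate
Product: 2 (1Z)-1-ethoxy-3-methyl-1-(tert-butyldimethylsilyloxy)buta-1,3-diene
Conditions: LDA (commercial solution), THF/DMPU, −78 °C; TBSCl, −78 °C → rt
Reagents that add atoms: tert-butyldimethylsilyl chloride, CC(C)(C)[Si](C)(C)Cl
Why: kinetic γ-deprotonation of the β,β-dimethyl enoate and O-silylation of the extended enolate (silyl dienol ether formation) should give the dienolate; no stereocentre, and the ketene acetal geometry is of no consequence.

Step 2
Reactants: 2 (1Z)-1-ethoxy-3-methyl-1-(tert-butyldimethylsilyloxy)buta-1,3-diene; 3 3-methylbut-2-enal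
Product: 4 ethyl (2E,5S)-5-hydroxy-3,7-dimethylocta-2,6-dienoate
Conditions: N-tosyl-D-tryptophan + PhBCl2 (1.0 equiv each, CH2Cl2, rt, then evaporated, giving the B-phenyl oxazaborolidinone); i-PrOH (1.1 equiv), n-PrCN, −78 °C; aq. NaHCO3
Reagents that add atoms: none
Why: vinylogous Mukaiyama aldol addition, in which the boron Lewis acid activates the enal and the dienolate attacks through its γ-CH2 terminus; reagent control sets the 5S carbinol (the L-tryptophan reagent would be used if the sense were opposite), and the C2=C3 geometry is irrelevant because step 7 erases it.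

Step 3
Reactants: 4 ethyl (2E,5S)-5-hydroxy-3,7-dimethylocta-2,6-dienoate
Product: 5 ethyl (2E,5S)-5-(tert-butyldimethylsilyloxy)-3,7-dimethylocta-2,6-dienoate
Conditions: TBSCl, imidazole, DMF, rt
Reagents that add atoms: tert-butyldimethylsilyl chloride, CC(C)(C)[Si](C)(C)Cl
Why: routine silylation of a secondary allylic alcohol (protection); the stereocentre is not touched.

Step 4
Reactants: 5 ethyl (2E,5S)-5-(tert-butyldimethylsilyloxy)-3,7-dimethylocta-2,6-dienoate
Product: 6 ethyl (2E,5S,6E)-5-(tert-butyldimethylsilyloxy)-8-hydroxy-3,7-dimethylocta-2,6-dienoate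
Conditions: SeO2 (0.3 equiv), t-BuOOH, CH2Cl2, 0 °C → rt
Reagents that add atoms: tert-butyl hydroperoxide, CC(C)(C)OO
Why: catalytic SeO2 allylic hydroxylation (ene reaction, then [2,3]-shift) oxidises the E-methyl group of a gem-dimethyl trisubstituted alkene and leaves the electron-poor enoate alkene alone; this fixes the 6E geometry.

Step 5
Reactants: 6 ethyl (2E,5S,6E)-5-(tert-butyldimethylsilyloxy)-8-hydroxy-3,7-dimethylocta-2,6-dienoate
Product: 7 ethyl (2E,5S,6E)-5,8-bis(tert-butyldimethylsilyloxy)-3,7-dimethylocta-2,6-dienoate
Conditions: TBSCl, imidazole, DMF, rt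
Reagents that add atoms: tert-butyldimethylsilyl chloride, CC(C)(C)[Si](C)(C)Cl
Why: silylation of the primary allylic alcohol (protection) so that the acid can later be activated.

Step 6
Reactants: 7 ethyl (2E,5S,6E)-5,8-bis(tert-butyldimethylsilyloxy)-3,7-dimethylocta-2,6-dienoate
Product: 8 (2E,5S,6E)-5,8-bis(tert-butyldimethylsilyloxy)-3,7-dimethylocta-2,6-dienoic acid
Conditions: LiOH·H2O, THF/MeOH/H2O, 40 °C; then 1 M HCl to pH 4, 0 °C
Reagents that add atoms: lithium hydroxide, [Li+].[OH-]
Why: saponification of the ethyl ester; silyl ethers and the stereocentre should survive the mild base and the brief cold acidification.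

Step 7
Reactants: 8 (2E,5S,6E)-5,8-bis(tert-butyldimethylsilyloxy)-3,7-dimethylocta-2,6-dienoic acid
Product: 11 4-(tert-butyldimethylsilyloxy)-7-[(tert-butyldimethylsilyloxy)methyl]-7-methyl-2-methylidenebicyclo[3.1.1]heptan-6-one (silyloxymethyl on C7 syn to the C6 carbonyl bridge, methyl syn to the C2–C4 bridge, silyloxy on C4 on the side of the carbonyl bridge; absolute configuration as in the SMILES), via acid chloride 9 (not isolated), via vinylketene 10 (not isolated)
Conditions: NaH, benzene, 0 °C; (COCl)2, 0 °C → rt; evaporate; Et3N (3 equiv), toluene (0.01 M), reflux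
Reagents that add atoms: none
Why: γ-dehydrochlorination of the enoyl chloride gives a vinylketene that should undergo the known intramolecular ketene–alkene [2+2] cycloaddition in the bridged mode (the ketene carbonyl carbon bonds to the internal alkene carbon, the later C11, because the terminal carbon, the later C10, is the more substituted), suprafacially on the alkene, so that the 6E geometry places the silyloxymethyl group syn to the carbonyl bridge, while the silyloxy-bearing carbon relays the facial sense (see assumption) and so fixes C4, C10 and C11.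

Step 8
Reactants: 11 bicyclic ketone (as named in step 7)
Product: 12 4-(tert-butyldimethylsilyloxy)-7-[(tert-butyldimethylsilyloxy)methyl]-7-methyl-2-methylidene-6-[(phenylsulfonyl)methylidene]bicyclo[3.1.1]heptane (numbering as in 11; mixture of isomers at the sulfonyl alkene)
Conditions: PhSO2CH2SiMe3, n-BuLi, THF, −78 °C; then 11, −78 → 0 °C
Reagents that add atoms: [(phenylsulfonyl)methyl]trimethylsilane, C[Si](C)(C)CS(=O)(=O)c1ccccc1
Why: Peterson olefination, in which the α-silyl α-sulfonyl carbanion adds to the strained, non-enolisable cyclobutanone and the β-silyl alkoxide eliminates at low temperature before ring cleavage can compete; no stereocentre, and either alkene isomer serves.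

Step 9
Reactants: 12 bis-silyl vinyl sulfone (as named in step 8)
Product: 13 [4-(tert-butyldimethylsilyloxy)-7-methyl-2-methylidene-6-[(phenylsulfonyl)methylidene]bicyclo[3.1.1]heptan-7-yl]methanol (numbering as in 11)
Conditions: HF·pyridine, pyridine, THF, 0 °C
Reagents that add atoms: none
Why: buffered HF·pyridine should cleave the primary silyl ether faster than the more hindered secondary one (selective desilylation).

Step 10
Reactants: 13 primary alcohol (as named in step 9)
Product: 14 4-(tert-butyldimethylsilyloxy)-7-(chloromethyl)-7-methyl-2-methylidene-6-[(phenylsulfonyl)methylidene]bicyclo[3.1.1]heptane (numbering as in 11)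
Conditions: PPh3, CCl4, MeCN, 60 °C
Reagents that add atoms: carbon tetrachloride, ClC(Cl)(Cl)Cl
Why: Appel chlorination, a displacement on the alkoxyphosphonium ion that tolerates neopentyl carbons and passes through no carbocation, so the cyclobutylcarbinyl system should not ring-expand.

Step 11
Reactants: 14 chloride (as named in step 10)
Product: 15 7-(chloromethyl)-7-methyl-2-methylidene-6-[(phenylsulfonyl)methylidene]bicyclo[3.1.1]heptan-4-ol (numbering as in 11; hydroxyl on the side of the sulfonylmethylidene bridge)
Conditions: 48% aq. HF, MeCN, rt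
Reagents that add atoms: none
Why: acidic fluoride desilylation frees the C1 hydroxyl that directs step 12 and serves as an alkoxide in step 14; vinyl sulfone and alkyl chloride are inert.

Step 12
Reactants: 15 hydroxy vinyl sulfone (as named in step 11)
Product: 16 7-(chloromethyl)-2,7-dimethyl-6-[(phenylsulfonyl)methyl]bicyclo[3.1.1]heptan-4-ol (numbering as in 11; chloromethyl on C7 and sulfonylmethyl on C6 cis, pointing toward each other; configuration as in the SMILES)
Conditions: H2 (1 atm), [Ir(cod)(PCy3)(py)]PF6 (5 mol %), CH2Cl2, rt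
Reagents that add atoms: none
Why: hydroxyl-directed hydrogenation, in which the cationic iridium catalyst binds the C1 hydroxyl (on the three-carbon bridge, on the side of the C5 bridge) and delivers H2 to both alkenes from that side, so that hydrogen enters C5 from the face of the three-carbon bridge and the sulfonylmethyl group is pushed syn to the chloromethyl group (C5 set); the new C3 methine is of no consequence because step 15 planarises it.

Step 13
Reactants: 16 hydroxy sulfone (as named in step 12)
Product: 18 7-(chloromethyl)-2,7-dimethyl-6-[2-(phenylsulfonyl)propan-2-yl]bicyclo[3.1.1]heptan-4-ol (numbering as in 11), via monomethyl sulfone 17 (not isolated)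
Conditions: n-BuLi (2.1 equiv), THF, −78 °C; MeI (1.05 equiv); n-BuLi (1.1 equiv), −78 °C; MeI (1.1 equiv), −78 → −20 °C; H2O
Reagents that add atoms: iodomethane, CI
Why: two successive deprotonation–methylation cycles of the α-sulfonyl carbanion (sulfone alkylation) build the gem-dimethyl carbon C6; at −78 °C the lithium alkoxide is far less nucleophilic than the carbanion, and the sulfonyl-bearing stereocentre of 17 disappears in 18.

Step 14
Reactants: 18 chloro sulfone (as named in step 13); 19 1,4-dimethylpiperazine-2,3-dione
Product: 22 1-hydroxylongipinane-7,8-dione (tricyclic skeleton of the target with C1 carbinol, saturated C2–C3 and C3 methyl; configuration as in the SMILES), via trilithium species 20 (not isolated), via bis-hemiaminal dialkoxide 21 (not isolated)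
Conditions: n-BuLi (1.0 equiv), THF, −78 °C; lithium 4,4′-di-tert-butylbiphenylide (4.4 equiv, titrated to a persistent green colour), −78 °C; 19 (1.0 equiv, slow addition), −78 → −20 °C; 2 M HCl, 0 °C
Reagents that add atoms: none
Why: Proposed new method: after deprotonation of the C1 hydroxyl, electron transfer from lithium 4,4′-di-tert-butylbiphenylide cleaves the C9–Cl bond and the tertiary C6–SO2Ph bond, and the radicals are reduced to carbanions faster than the saturated cyclobutylcarbinyl framework can open, so a 1,5-dilithium species with both C–Li bonds pointing toward each other across the cyclobutane should result; the primary C9–Li adds to one amide carbonyl of 19, the tertiary C6–Li then adds to the neighbouring carbonyl, and both chelated N,O-tetrahedral adducts survive until aqueous acid releases the 7,8-dione. The closest known reaction type is the twofold addition of organolithium or Grignard reagents to 1,4-dimethylpiperazine-2,3-dione, which gives 1,2-diketones without over-addition, combined with reductive lithiation of alkyl chlorides and of tertiary alkyl phenyl sulfones; new is its annulative use with a dilithium reagent that contains a tertiary centre. The seven-membered ring C5–C6–C7–C8–C9–C10–C11 is closed by the second addition in a 7-exo-trig mode at the amide carbonyl. No stereocentre is formed, and C4, C5, C10 and C11 are not touched. The step needs single addition at each carbonyl and ring closure rather than oligomerisation or C–C fragmentation: the stable tetrahedral intermediates stop at the ketone level, the rigid cis-1,3 arrangement of the two arms about 3 Å apart and the slow addition of 19 favour closure, and the C1 alkoxide (a poor leaving group) together with the absence of any π-system next to the ring should keep the cyclobutylcarbinyl anions intact.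

Step 15
Reactants: 22 1-hydroxylongipinane-7,8-dione
Product: 23 longipin-2-ene-1,7,8-trione
Conditions: 2-iodoxybenzoic acid (3.5 equiv), DMSO, 80 °C
Reagents that add atoms: none
Why: 2-iodoxybenzoic acid first oxidises the C1 carbinol to the ketone and then dehydrogenates it toward C2–C3 (α,β-dehydrogenation), the only side that can enolise because C11 is a bridgehead, while the 7,8-dione has no β-hydrogen on C10 and cannot be desaturated; no stereocentre is formed and C3 is planarised.

Step 16
Reactants: 23 longipin-2-ene-1,7,8-trione
Product: 24 8-hydroxylongipin-2-ene-1,7-dione (8S; configuration as in the SMILES)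
Conditions: RuCl[(S,S)-TsDPEN](p-cymene) (2 mol %), HCO2H/Et3N (5:2), DMF, rt
Reagents that add atoms: none
Why: asymmetric transfer hydrogenation should reduce the activated 1,2-dione much faster than the hindered enone and attack the less hindered C8 carbonyl (C7 is flanked by the quaternary C6), with catalyst control setting C8 (the (R,R)-catalyst would be used if the sense were opposite).

Step 17
Reactants: 24 8-hydroxylongipin-2-ene-1,7-dione
Product: 25 trans-7,8-dihydroxylongipin-2-en-1-one (configuration as in the SMILES)
Conditions: Me4NBH(OAc)3, MeCN/AcOH (1:1), −20 °C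
Reagents that add atoms: none
Why: hydroxyl-directed reduction (Evans–Saksena type), in which the C8 alkoxy-triacetoxyborohydride delivers hydride intramolecularly to the C7 ketone on the face of the C8–O bond and so gives the trans-diol (C7 set by C8); the enone has no directing hydroxyl and should not be reduced.

Step 18
Reactants: 25 trans-7,8-dihydroxylongipin-2-en-1-one
Product: 26 trans-7-hydroxy-8-(isobutyryloxy)longipin-2-en-1-one
Conditions: (i-PrCO)2O (1.1 equiv), pyridine, DMAP (5 mol %), CH2Cl2, −20 °C
Reagents that add atoms: isobutyric anhydride, CC(C)C(=O)OC(=O)C(C)C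
Why: selective esterification, since the C8 hydroxyl next to the C9 methylene is far more accessible than the neopentyl C7 hydroxyl next to the quaternary C6; no stereocentre is touched.

Step 19
Reactants: 26 trans-7-hydroxy-8-(isobutyryloxy)longipin-2-en-1-one; 27 angelic acid, (Z)-2-methylbut-2-enoic acid
Product: 29 trans-7-(angeloyloxy)-8-(isobutyryloxy)longipin-2-en-1-one (CNP0286736.1), via mixed anhydride 28 (not isolated)
Conditions: 27, 2,4,6-trichlorobenzoyl chloride, Et3N, toluene, rt; then 26, DMAP, toluene, 70 °C
Reagents that add atoms: none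
Why: Yamaguchi esterification, in which the mixed 2,4,6-trichlorobenzoic anhydride of angelic acid with DMAP acylates the hindered C7 hydroxyl under conditions in which the Z-alkene of angelates is normally retained.

**Compound list**

1 | ethyl 3-methylbut-2-enoate | CCOC(=O)C=C(C)C | starting material
2 | (1Z)-1-ethoxy-3-methyl-1-(tert-butyldimethylsilyloxy)buta-1,3-diene | CCO/C(O[Si](C)(C)C(C)(C)C)=C/C(C)=C | intermediate
3 | 3-methylbut-2-enal | CC(C)=CC=O | starting material
4 | ethyl (2E,5S)-5-hydroxy-3,7-dimethylocta-2,6-dienoate | CCOC(=O)/C=C(\C)C[C@H](O)C=C(C)C | intermediate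
5 | ethyl (2E,5S)-5-(tert-butyldimethylsilyloxy)-3,7-dimethylocta-2,6-dienoate | CCOC(=O)/C=C(\C)C[C@H](O[Si](C)(C)C(C)(C)C)C=C(C)C | intermediate
6 | ethyl (2E,5S,6E)-5-(tert-butyldimethylsilyloxy)-8-hydroxy-3,7-dimethylocta-2,6-dienoate | CCOC(=O)/C=C(\C)C[C@H](O[Si](C)(C)C(C)(C)C)/C=C(\C)CO | intermediate
7 | ethyl (2E,5S,6E)-5,8-bis(tert-butyldimethylsilyloxy)-3,7-dimethylocta-2,6-dienoate | CCOC(=O)/C=C(\C)C[C@H](O[Si](C)(C)C(C)(C)C)/C=C(\C)CO[Si](C)(C)C(C)(C)C | intermediate
8 | (2E,5S,6E)-5,8-bis(tert-butyldimethylsilyloxy)-3,7-dimethylocta-2,6-dienoic acid | OC(=O)/C=C(\C)C[C@H](O[Si](C)(C)C(C)(C)C)/C=C(\C)CO[Si](C)(C)C(C)(C)C | intermediate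
9 | (2E,5S,6E)-5,8-bis(tert-butyldimethylsilyloxy)-3,7-dimethylocta-2,6-dienoyl chloride (not isolated) | ClC(=O)/C=C(\C)C[C@H](O[Si](C)(C)C(C)(C)C)/C=C(\C)CO[Si](C)(C)C(C)(C)C | intermediate
10 | (5S,6E)-5,8-bis(tert-butyldimethylsilyloxy)-7-methyl-3-methylideneocta-1,6-dien-1-one, vinylketene (not isolated) | O=C=CC(=C)C[C@H](O[Si](C)(C)C(C)(C)C)/C=C(\C)CO[Si](C)(C)C(C)(C)C | intermediate
11 | 4-(tert-butyldimethylsilyloxy)-7-[(tert-butyldimethylsilyloxy)methyl]-7-methyl-2-methylidenebicyclo[3.1.1]heptan-6-one | CC(C)(C)[Si](C)(C)OC[C@@]1(C)[C@@H]2[C@@H](O[Si](C)(C)C(C)(C)C)CC(=C)[C@H]1C2=O | intermediate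
12 | 6-[(phenylsulfonyl)methylidene] analogue of 11 (sulfonyl alkene isomers, descriptor left open) | CC(C)(C)[Si](C)(C)OC[C@@]1(C)[C@@H]2[C@@H](O[Si](C)(C)C(C)(C)C)CC(=C)[C@H]1C2=CS(=O)(=O)c1ccccc1 | intermediate
13 | [4-(tert-butyldimethylsilyloxy)-7-methyl-2-methylidene-6-[(phenylsulfonyl)methylidene]bicyclo[3.1.1]heptan-7-yl]methanol | OC[C@@]1(C)[C@@H]2[C@@H](O[Si](C)(C)C(C)(C)C)CC(=C)[C@H]1C2=CS(=O)(=O)c1ccccc1 | intermediate
14 | 4-(tert-butyldimethylsilyloxy)-7-(chloromethyl)-7-methyl-2-methylidene-6-[(phenylsulfonyl)methylidene]bicyclo[3.1.1]heptane | ClC[C@@]1(C)[C@@H]2[C@@H](O[Si](C)(C)C(C)(C)C)CC(=C)[C@H]1C2=CS(=O)(=O)c1ccccc1 | intermediate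
15 | 7-(chloromethyl)-7-methyl-2-methylidene-6-[(phenylsulfonyl)methylidene]bicyclo[3.1.1]heptan-4-ol | ClC[C@@]1(C)[C@@H]2[C@@H](O)CC(=C)[C@H]1C2=CS(=O)(=O)c1ccccc1 | intermediate
16 | 7-(chloromethyl)-2,7-dimethyl-6-[(phenylsulfonyl)methyl]bicyclo[3.1.1]heptan-4-ol | ClC[C@@]1(C)[C@@H]2[C@@H](O)C[C@H](C)[C@H]1[C@@H]2CS(=O)(=O)c1ccccc1 | intermediate
17 | 7-(chloromethyl)-2,7-dimethyl-6-[1-(phenylsulfonyl)ethyl]bicyclo[3.1.1]heptan-4-ol (epimers at the sulfonyl carbon; not isolated) | ClC[C@@]1(C)[C@@H]2[C@@H](O)C[C@H](C)[C@H]1[C@@H]2C(C)S(=O)(=O)c1ccccc1 | intermediate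
18 | 7-(chloromethyl)-2,7-dimethyl-6-[2-(phenylsulfonyl)propan-2-yl]bicyclo[3.1.1]heptan-4-ol | ClC[C@@]1(C)[C@@H]2[C@@H](O)C[C@H](C)[C@H]1[C@@H]2C(C)(C)S(=O)(=O)c1ccccc1 | intermediate
19 | 1,4-dimethylpiperazine-2,3-dione | CN1CCN(C)C(=O)C1=O | starting material
20 | trilithium species: lithium alkoxide at C1, C9–Li, C6–Li (not isolated) | [Li]C[C@@]1(C)[C@@H]2[C@@H](O[Li])C[C@H](C)[C@H]1[C@@H]2C(C)(C)[Li] | intermediate
21 | bis-hemiaminal dialkoxide, piperazine fused at C7–C8 (aminal carbons undefined; not isolated) | [Li]OC12C[C@@]3(C)[C@@H]4[C@@H](O[Li])C[C@H](C)[C@H]3[C@@H]4C(C)(C)C1(O[Li])N(C)CCN2C | intermediate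
22 | 1-hydroxylongipinane-7,8-dione | O=C1C(=O)C[C@@]2(C)[C@@H]3[C@@H](O)C[C@H](C)[C@H]2[C@@H]3C1(C)C | intermediate
23 | longipin-2-ene-1,7,8-trione | O=C1C(=O)C[C@@]2(C)[C@@H]3C(=O)C=C(C)[C@H]2[C@@H]3C1(C)C | intermediate
24 | (8S)-8-hydroxylongipin-2-ene-1,7-dione | O=C1[C@@H](O)C[C@@]2(C)[C@@H]3C(=O)C=C(C)[C@H]2[C@@H]3C1(C)C | intermediate
25 | trans-7,8-dihydroxylongipin-2-en-1-one | O[C@@H]1[C@@H](O)C[C@@]2(C)[C@@H]3C(=O)C=C(C)[C@H]2[C@@H]3C1(C)C | intermediate
26 | trans-7-hydroxy-8-(isobutyryloxy)longipin-2-en-1-one | O[C@@H]1[C@@H](OC(=O)C(C)C)C[C@@]2(C)[C@@H]3C(=O)C=C(C)[C@H]2[C@@H]3C1(C)C | intermediate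
27 | angelic acid, (Z)-2-methylbut-2-enoic acid | C/C=C(/C)C(=O)O | starting material
28 | angelic 2,4,6-trichlorobenzoic anhydride (not isolated) | C/C=C(/C)C(=O)OC(=O)c1c(Cl)cc(Cl)cc1Cl | intermediate
29 | trans-7-(angeloyloxy)-8-(isobutyryloxy)longipin-2-en-1-one, CNP0286736.1 | C/C=C(/C)C(=O)O[C@@H]1[C@@H](OC(=O)C(C)C)C[C@@]2(C)[C@@H]3C(=O)C=C(C)[C@H]2[C@@H]3C1(C)C | target

Total step count: 19. Longest linear sequence: 19 steps (1 → 29).

**Steps most likely to fail**

Step 14 (Proposed new method). What may go wrong: after the first C–Li addition the hindered tertiary alkyllithium may be protonated or may add to a second oxamide molecule, so that open-chain or oligomeric products form instead of the ring; partial C–C fragmentation of the cyclobutylcarbinyl anions is a second loss channel. Fallback, from 18 back to the route at 23: the hydroxyl deprotonation and reductive lithiation of 18 are kept, but the dilithium species is quenched with N,N-dimethylformamide, a small electrophile that each C–Li bond takes up independently, which after acidic work-up would give the dialdehyde 7,8-seco-1-hydroxylongipinane-7,8-dial F1. An intramolecular benzoin reaction (3-benzyl-5-(2-hydroxyethyl)-4-methylthiazolium chloride, Et3N, EtOH, 70 °C), in which the unhindered C8 aldehyde forms the acyl-anion equivalent and attacks the neopentyl C7 aldehyde, would close the seven-membered ring as the acyloin 1,7-dihydroxylongipinan-8-one F2. 2-Iodoxybenzoic acid (DMSO, 80 °C) would then oxidise both carbinols and dehydrogenate C2–C3, which returns to the route at 23.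

Step 12. What may go wrong: hydrogen has to be delivered so that the sulfonylmethyl group ends in the crowded position syn to the chloromethyl group; poor facial selectivity at C5, or stalling of the iridium catalyst through binding to the sulfone, would erode the one stereocentre on which ring closure depends. Fallback, from 15 back to the route at 16: the hydroxyl would direct a hydride instead of hydrogen. Treatment of 15 with NaAlH2(OCH2CH2OMe)2 (toluene/THF, −40 °C) binds aluminium to the C1 oxygen and delivers hydride intramolecularly to C5, the β-carbon of the vinyl sulfone, from the face of the three-carbon bridge, which would give 7-(chloromethyl)-7-methyl-2-methylidene-6-[(phenylsulfonyl)methyl]bicyclo[3.1.1]heptan-4-ol F3. Hydrogenation of the remaining exocyclic methylene (H2, Pd/C, EtOAc) then gives 16; either C3 epimer serves, since step 15 planarises C3.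

Step 19. What may go wrong: acylation of the neopentyl C7 hydroxyl is slow, which gives time for Z → E isomerisation of the activated angelate (tiglate formation) and for 1,2-migration of the isobutyryl group. Fallback, from 26 back to the route at 29: the alkene would be built on the molecule with its geometry controlled by the olefination. Acylation of 26 with 2-[bis(2,2,2-trifluoroethoxy)phosphoryl]propanoic acid (N,N′-dicyclohexylcarbodiimide, DMAP, CH2Cl2) would give the 7-O-[2-(bis(2,2,2-trifluoroethoxy)phosphoryl)propanoyl] ester F4. A Z-selective Horner–Wadsworth–Emmons reaction (Still–Gennari variant: KN(SiMe3)2, 18-crown-6, THF, −78 °C, then acetaldehyde) would then give the (Z)-2-methylbut-2-enoate, that is 29.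

Further compounds
F1 | step 14 | 7,8-seco-1-hydroxylongipinane-7,8-dial (CH2CHO on C10, CMe2CHO on C5) | O=CC[C@@]1(C)[C@@H]2[C@@H](O)C[C@H](C)[C@H]1[C@@H]2C(C)(C)C=O
F2 | step 14 | 1,7-dihydroxylongipinan-8-one (C7 carbinol epimers) | O=C1C[C@@]2(C)[C@@H]3[C@@H](O)C[C@H](C)[C@H]2[C@@H]3C(C)(C)C1O
F3 | step 12 | 7-(chloromethyl)-7-methyl-2-methylidene-6-[(phenylsulfonyl)methyl]bicyclo[3.1.1]heptan-4-ol | ClC[C@@]1(C)[C@@H]2[C@@H](O)CC(=C)[C@H]1[C@@H]2CS(=O)(=O)c1ccccc1
F4 | step 19 | trans-8-(isobutyryloxy)-7-{2-[bis(2,2,2-trifluoroethoxy)phosphoryl]propanoyloxy}longipin-2-en-1-one (epimers at the phosphonate carbon) | CC(C(=O)O[C@@H]1[C@@H](OC(=O)C(C)C)C[C@@]2(C)[C@@H]3C(=O)C=C(C)[C@H]2[C@@H]3C1(C)C)P(=O)(OCC(F)(F)F)OCC(F)(F)F
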